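**Plan**

- Numbering: ring A is the 3,4,5-trimethoxyphenyl ring and ring B the methyl vanillate ring; C7 is the benzylic carbinol on ring A, C8 the carbon carrying the ether oxygen to ring B, C9 the methyl group. The target is the threo (7S,8S) isomer.
- Retrosynthesis: C9 is first raised to the carboxyl level, which exposes the array C7(OH)–C8(OAr)–C9(=O). Here the two stereocentres flank a single C–C bond with oxygen on both carbons, the pattern of a glycolate aldol. The C7–C8 bond is cut first, then the C9–N imide bond, then the ring B O–CH2 ether bond.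
- Forward: the chain is joined in the order ring B phenol plus a C2 acetate unit (O-alkylation), attachment of (R)-4-benzyloxazolidin-2-one, and boron aldol with 3,4,5-trimethoxybenzaldehyde (C7–C8). No ring is formed anywhere in the route. C9 is then taken from imide carbonyl to CH2OH, CH2OTs, CH2I and CH3.
- Stereochemistry: C7 and C8 are both created in the aldol. The Z-boron enolate in a chair transition state gives the syn pair, the (R)-benzyl auxiliary fixes its absolute sense, and no later step touches either centre.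

Key step: step 4

Remark: methyl vanillate, tert-butyl bromoacetate, (R)-4-benzyloxazolidin-2-one and 3,4,5-trimethoxybenzaldehyde are taken to be commercial, and the ring B methyl ester is carried unprotected through the whole sequence.

**Route**

Step 1
Reactants: 1 methyl vanillate (methyl 4-hydroxy-3-methoxybenzoate); 2 tert-butyl bromoacetate
Product: 3 methyl 4-(2-tert-butoxy-2-oxoethoxy)-3-methoxybenzoate
Conditions: K2CO3, acetone, reflux
Reagents that add atoms: none
Why: Williamson ether synthesis, in which the phenoxide of 1 (the only acidic site) displaces bromide from the activated α-bromo ester by SN2 while both esters resist the carbonate base.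

Step 2
Reactants: 3 methyl 4-(2-tert-butoxy-2-oxoethoxy)-3-methoxybenzoate
Product: 4 [2-methoxy-4-(methoxycarbonyl)phenoxy]acetic acid
Conditions: TFA, CH2Cl2 (1:1), rt
Reagents that add atoms: none
Why: Acidolysis of a tert-butyl ester with loss of isobutene is selective, because the methyl benzoate and the aryl methyl ethers are stable to TFA at room temperature.

Step 3
Reactants: 4 [2-methoxy-4-(methoxycarbonyl)phenoxy]acetic acid; 5 (R)-4-benzyloxazolidin-2-one
Product: 7 (R)-4-benzyl-3-{[2-methoxy-4-(methoxycarbonyl)phenoxy]acetyl}oxazolidin-2-one, via pivalic mixed anhydride 6 (not isolated)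
Conditions: PivCl, Et3N, THF, −20 °C; then LiCl, 5, −20 °C → rt
Reagents that add atoms: none
Why: N-Acylation of an oxazolidinone through a mixed pivalic anhydride with LiCl/Et3N activation, in which the carbamate nitrogen attacks the unhindered aryloxyacetyl carbonyl and no strong base or nucleophile that could attack the ring B ester is present.

Step 4
Reactants: 7 (R)-4-benzyl-3-{[2-methoxy-4-(methoxycarbonyl)phenoxy]acetyl}oxazolidin-2-one; 8 3,4,5-trimethoxybenzaldehyde
Product: 11 (R)-4-benzyl-3-{(2R,3S)-3-hydroxy-2-[2-methoxy-4-(methoxycarbonyl)phenoxy]-3-(3,4,5-trimethoxyphenyl)propanoyl}oxazolidin-2-one, via Z-dibutylboron enolate 9 (not isolated), via dibutylboron aldolate 10 (not isolated)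
Conditions: Bu2BOTf (1.2 equiv), iPr2NEt (1.4 equiv), CH2Cl2, −78 → 0 °C; then 8, −78 → 0 °C; then pH 7 phosphate buffer, MeOH, 30% H2O2, 0 °C
Reagents that add atoms: none
Why: Bu2BOTf and iPr2NEt enolize the imide to the Z-dibutylboron enolate 9 (aryloxy group cis to the boron-bound oxygen), and boron then binds the aldehyde so that the C7–C8 bond forms in a closed six-membered chair (Zimmerman–Traxler) transition state; the closest known reaction is the Evans syn aldol of N-(alkoxyacetyl)oxazolidinones (glycolate aldol). No ring is closed, since the step joins two acyclic fragments through one C–C bond. C8 is controlled by the auxiliary: boron can hold only the enolate and aldehyde oxygens, so the oxazolidinone carbonyl turns away from the enolate oxygen, the (R)-benzyl group covers one enolate face, and the aldehyde adds to the other to give the 2R centre. C7 is controlled relative to C8 by the Z geometry and the chair, in which the trimethoxyphenyl group sits equatorial, so the 2,3-syn (2R,3S) adduct should result, which corresponds to the threo (7S,8S) array once C9 is a methyl group. The step needs syn over anti selectivity, one enolate face over the other, and enolization at the aryloxyacetyl CH2 only; the Z-enolate and auxiliary secure the first two, and the absence of any other enolizable C–H (neither the aldehyde nor the ring B ester has one) secures the third. Oxidative work-up cleaves the boron aldolate 10 to the free carbinol without touching the methyl ester.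

Step 5
Reactants: 11 (R)-4-benzyl-3-{(2R,3S)-3-hydroxy-2-[2-methoxy-4-(methoxycarbonyl)phenoxy]-3-(3,4,5-trimethoxyphenyl)propanoyl}oxazolidin-2-one
Product: 12 methyl 4-{[(1S,2S)-1,3-dihydroxy-1-(3,4,5-trimethoxyphenyl)propan-2-yl]oxy}-3-methoxybenzoate
Conditions: NaBH4, THF/H2O (4:1), 0 °C → rt
Reagents that add atoms: none
Why: Reductive cleavage of an N-acyloxazolidinone with NaBH4 in wet THF, in which hydride adds to the activated exocyclic imide carbonyl and the released aldehyde is reduced on to the C9 primary alcohol, while the methyl benzoate is too unreactive toward NaBH4 at this temperature and C7 and C8 are not involved.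

Step 6
Reactants: 12 methyl 4-{[(1S,2S)-1,3-dihydroxy-1-(3,4,5-trimethoxyphenyl)propan-2-yl]oxy}-3-methoxybenzoate
Product: 13 (2S,3S)-3-hydroxy-2-[2-methoxy-4-(methoxycarbonyl)phenoxy]-3-(3,4,5-trimethoxyphenyl)propyl 4-methylbenzenesulfonate
Conditions: TsCl (1.1 equiv), pyridine, CH2Cl2, 0 °C
Reagents that add atoms: p-toluenesulfonyl chloride, Cc1ccc(cc1)S(=O)(=O)Cl
Why: Site-selective sulfonylation, in which the unhindered primary C9 hydroxyl reacts with TsCl much faster at 0 °C than the hindered secondary benzylic C7 hydroxyl.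

Step 7
Reactants: 13 (2S,3S)-3-hydroxy-2-[2-methoxy-4-(methoxycarbonyl)phenoxy]-3-(3,4,5-trimethoxyphenyl)propyl 4-methylbenzenesulfonate
Product: 14 methyl 4-{[(1S,2R)-1-hydroxy-3-iodo-1-(3,4,5-trimethoxyphenyl)propan-2-yl]oxy}-3-methoxybenzoate
Conditions: NaI, acetone, reflux
Reagents that add atoms: sodium iodide, [Na+].[I-]
Why: Finkelstein reaction, in which iodide displaces the primary tosylate at C9 by SN2, driven by precipitation of sodium tosylate, under neutral conditions that leave the free C7 hydroxyl and both stereocentres alone (the descriptor at C8 changes only through ligand priority).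

Step 8
Reactants: 14 methyl 4-{[(1S,2R)-1-hydroxy-3-iodo-1-(3,4,5-trimethoxyphenyl)propan-2-yl]oxy}-3-methoxybenzoate
Product: 15 methyl 4-{[(1S,2S)-1-hydroxy-1-(3,4,5-trimethoxyphenyl)propan-2-yl]oxy}-3-methoxybenzoate (CNP0078566.1)
Conditions: Bu3SnH, AIBN (cat.), toluene, 80 °C
Reagents that add atoms: none
Why: Radical-chain dehalogenation, in which the tributylstannyl radical abstracts iodine and the primary C9 radical takes hydrogen from Bu3SnH much faster than it could expel the aryloxy group, so the ester, the free hydroxyl and both stereocentres should remain intact.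

**Compound list**

1 | methyl vanillate (methyl 4-hydroxy-3-methoxybenzoate) | COC(=O)c1ccc(O)c(OC)c1 | starting material
2 | tert-butyl bromoacetate | CC(C)(C)OC(=O)CBr | starting material
3 | methyl 4-(2-tert-butoxy-2-oxoethoxy)-3-methoxybenzoate | COC(=O)c1ccc(OCC(=O)OC(C)(C)C)c(OC)c1 | intermediate
4 | [2-methoxy-4-(methoxycarbonyl)phenoxy]acetic acid | COC(=O)c1ccc(OCC(=O)O)c(OC)c1 | intermediate
5 | (R)-4-benzyloxazolidin-2-one | O=C1N[C@H](Cc2ccccc2)CO1 | starting material
6 | [2-methoxy-4-(methoxycarbonyl)phenoxy]acetic pivalic anhydride | COC(=O)c1ccc(OCC(=O)OC(=O)C(C)(C)C)c(OC)c1 | intermediate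
7 | (R)-4-benzyl-3-{[2-methoxy-4-(methoxycarbonyl)phenoxy]acetyl}oxazolidin-2-one | COC(=O)c1ccc(OCC(=O)N2[C@H](Cc3ccccc3)COC2=O)c(OC)c1 | intermediate
8 | 3,4,5-trimethoxybenzaldehyde | COc1cc(C=O)cc(OC)c1OC | starting material
9 | (R)-4-benzyl-3-{(Z)-1-[(dibutylboranyl)oxy]-2-[2-methoxy-4-(methoxycarbonyl)phenoxy]ethenyl}oxazolidin-2-one (Z-boron enolate of 7) | COC(=O)c1ccc(O/C=C(\OB(CCCC)CCCC)N2[C@H](Cc3ccccc3)COC2=O)c(OC)c1 | intermediate
10 | O-dibutylboryl aldolate of 11 | COC(=O)c1ccc(O[C@@H](C(=O)N2[C@H](Cc3ccccc3)COC2=O)[C@@H](OB(CCCC)CCCC)c2cc(OC)c(OC)c(OC)c2)c(OC)c1 | intermediate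
11 | (R)-4-benzyl-3-{(2R,3S)-3-hydroxy-2-[2-methoxy-4-(methoxycarbonyl)phenoxy]-3-(3,4,5-trimethoxyphenyl)propanoyl}oxazolidin-2-one | COC(=O)c1ccc(O[C@@H](C(=O)N2[C@H](Cc3ccccc3)COC2=O)[C@@H](O)c2cc(OC)c(OC)c(OC)c2)c(OC)c1 | intermediate
12 | methyl 4-{[(1S,2S)-1,3-dihydroxy-1-(3,4,5-trimethoxyphenyl)propan-2-yl]oxy}-3-methoxybenzoate | COC(=O)c1ccc(O[C@@H](CO)[C@@H](O)c2cc(OC)c(OC)c(OC)c2)c(OC)c1 | intermediate
13 | (2S,3S)-3-hydroxy-2-[2-methoxy-4-(methoxycarbonyl)phenoxy]-3-(3,4,5-trimethoxyphenyl)propyl 4-methylbenzenesulfonate | COC(=O)c1ccc(O[C@@H](COS(=O)(=O)c2ccc(C)cc2)[C@@H](O)c2cc(OC)c(OC)c(OC)c2)c(OC)c1 | intermediate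
14 | methyl 4-{[(1S,2R)-1-hydroxy-3-iodo-1-(3,4,5-trimethoxyphenyl)propan-2-yl]oxy}-3-methoxybenzoate | COC(=O)c1ccc(O[C@@H](CI)[C@@H](O)c2cc(OC)c(OC)c(OC)c2)c(OC)c1 | intermediate
15 | methyl 4-{[(1S,2S)-1-hydroxy-1-(3,4,5-trimethoxyphenyl)propan-2-yl]oxy}-3-methoxybenzoate (CNP0078566.1) | COC(=O)c1ccc(O[C@@H](C)[C@@H](O)c2cc(OC)c(OC)c(OC)c2)c(OC)c1 | target

**Step count**

Total step count: 8. Longest linear sequence: 8 steps (1 to 15); compounds 2, 5 and 8 enter as purchased materials.

**Steps most likely to fail**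

Step 4. The enolization may be incomplete or poorly ordered. Boron can be tied up by the ring B ester and the methoxy oxygens, and the aryloxy-substituted enolate may react through a less organized transition state, so that conversion or the syn and facial selectivity falls short. The fallback keeps the C7–C8 aldol union but changes the auxiliary and the metal. It sets out from acid 4, which is coupled with (R)-4-benzylthiazolidine-2-thione (EDC·HCl, DMAP, CH2Cl2) to give (R)-4-benzyl-3-{[2-methoxy-4-(methoxycarbonyl)phenoxy]acetyl}thiazolidine-2-thione F1. Its chlorotitanium enolate (TiCl4, iPr2NEt, N-methyl-2-pyrrolidinone, CH2Cl2, 0 °C), formed under the conditions that favour the non-chelated chair, is expected to add to aldehyde 8 with the same syn sense. This would give (R)-4-benzyl-3-{(2R,3S)-3-hydroxy-2-[2-methoxy-4-(methoxycarbonyl)phenoxy]-3-(3,4,5-trimethoxyphenyl)propanoyl}thiazolidine-2-thione F2. NaBH4 in THF/EtOH at 0 °C then releases the thiazolidinethione, and the route is rejoined at diol 12.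

Step 6. Site selectivity in the sulfonylation may be lost: the secondary benzylic hydroxyl may be sulfonylated as well, or the hydroxy tosylate may close to an oxetane or suffer chloride substitution at the benzylic carbon. The fallback removes the competing hydroxyl before C9 is unmasked and sets out from aldol adduct 11.
- Silylation (TBSOTf, 2,6-lutidine, CH2Cl2, 0 °C) should give (R)-4-benzyl-3-{(2R,3S)-3-[(tert-butyldimethylsilyl)oxy]-2-[2-methoxy-4-(methoxycarbonyl)phenoxy]-3-(3,4,5-trimethoxyphenyl)propanoyl}oxazolidin-2-one F3.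
- NaBH4 in THF/H2O removes the auxiliary to give methyl 4-{[(1S,2S)-1-[(tert-butyldimethylsilyl)oxy]-3-hydroxy-1-(3,4,5-trimethoxyphenyl)propan-2-yl]oxy}-3-methoxybenzoate F4, in which the C9 hydroxyl is the only free one.
- Appel-type iodination (PPh3, I2, imidazole, CH2Cl2) gives methyl 4-{[(1S,2R)-1-[(tert-butyldimethylsilyl)oxy]-3-iodo-1-(3,4,5-trimethoxyphenyl)propan-2-yl]oxy}-3-methoxybenzoate F5.
- Bu3SnH with AIBN in toluene at 80 °C gives methyl 4-{[(1S,2S)-1-[(tert-butyldimethylsilyl)oxy]-1-(3,4,5-trimethoxyphenyl)propan-2-yl]oxy}-3-methoxybenzoate F6.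
- TBAF in THF removes the silyl group, and the route ends at target 15.

Step 5. Hydride may attack the wrong carbonyl (the ring B methyl ester or the endocyclic carbamate carbonyl, which would open the oxazolidinone), or the basic medium may cause retro-aldol cleavage of the C7–C8 bond. The fallback separates auxiliary removal from reduction and sets out from aldol adduct 11. LiOH/H2O2 in THF/H2O at 0 °C should cleave the exocyclic imide carbonyl selectively to (2R,3S)-3-hydroxy-2-[2-methoxy-4-(methoxycarbonyl)phenoxy]-3-(3,4,5-trimethoxyphenyl)propanoic acid F7. BH3·SMe2 in THF (0 °C → rt) then reduces the carboxylic acid in preference to the methyl benzoate, and the route is rejoined at diol 12.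

**Further compounds**

F1 | step 4 | (R)-4-benzyl-3-{[2-methoxy-4-(methoxycarbonyl)phenoxy]acetyl}thiazolidine-2-thione | COC(=O)c1ccc(OCC(=O)N2[C@H](Cc3ccccc3)CSC2=S)c(OC)c1
F2 | step 4 | (R)-4-benzyl-3-{(2R,3S)-3-hydroxy-2-[2-methoxy-4-(methoxycarbonyl)phenoxy]-3-(3,4,5-trimethoxyphenyl)propanoyl}thiazolidine-2-thione | COC(=O)c1ccc(O[C@@H](C(=O)N2[C@H](Cc3ccccc3)CSC2=S)[C@@H](O)c2cc(OC)c(OC)c(OC)c2)c(OC)c1
F3 | step 6 | (R)-4-benzyl-3-{(2R,3S)-3-[(tert-butyldimethylsilyl)oxy]-2-[2-methoxy-4-(methoxycarbonyl)phenoxy]-3-(3,4,5-trimethoxyphenyl)propanoyl}oxazolidin-2-one | COC(=O)c1ccc(O[C@@H](C(=O)N2[C@H](Cc3ccccc3)COC2=O)[C@@H](O[Si](C)(C)C(C)(C)C)c2cc(OC)c(OC)c(OC)c2)c(OC)c1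
F4 | step 6 | methyl 4-{[(1S,2S)-1-[(tert-butyldimethylsilyl)oxy]-3-hydroxy-1-(3,4,5-trimethoxyphenyl)propan-2-yl]oxy}-3-methoxybenzoate | COC(=O)c1ccc(O[C@@H](CO)[C@@H](O[Si](C)(C)C(C)(C)C)c2cc(OC)c(OC)c(OC)c2)c(OC)c1
F5 | step 6 | methyl 4-{[(1S,2R)-1-[(tert-butyldimethylsilyl)oxy]-3-iodo-1-(3,4,5-trimethoxyphenyl)propan-2-yl]oxy}-3-methoxybenzoate | COC(=O)c1ccc(O[C@@H](CI)[C@@H](O[Si](C)(C)C(C)(C)C)c2cc(OC)c(OC)c(OC)c2)c(OC)c1
F6 | step 6 | methyl 4-{[(1S,2S)-1-[(tert-butyldimethylsilyl)oxy]-1-(3,4,5-trimethoxyphenyl)propan-2-yl]oxy}-3-methoxybenzoate | COC(=O)c1ccc(O[C@@H](C)[C@@H](O[Si](C)(C)C(C)(C)C)c2cc(OC)c(OC)c(OC)c2)c(OC)c1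
F7 | step 5 | (2R,3S)-3-hydroxy-2-[2-methoxy-4-(methoxycarbonyl)phenoxy]-3-(3,4,5-trimethoxyphenyl)propanoic acid | COC(=O)c1ccc(O[C@@H](C(=O)O)[C@@H](O)c2cc(OC)c(OC)c(OC)c2)c(OC)c1
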